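**Plan**

- Retrosynthesis: cut C5'–C6' (alkenyl nucleophile plus C5' aldehyde), then the aryl ether bond O–C1' to 7-hydroxy-8-methoxycoumarin (the bicyclic lactone is bought whole), then move the C2'–C3' oxirane back to C1'–C2' and cut its two C–O bonds.
- Enabling feature (side chain numbered C1' = OCH2 to C7' = CMe2): C3' bears CH3, the oxirane oxygen and two two-carbon arms, C2'–C1' and C4'–C5', so it is the carbinol carbon of prochiral 3-methylpenta-1,4-dien-3-ol.
- Forward: one vinyl group of the dienol is epoxidised (the only ring made, first as the C1'–C2' oxirane), a Payne shift relocates the oxirane to C2'–C3', the freed C1'–OH is etherified with the coumarin phenol, the second vinyl group is taken to the C5' aldehyde, and C6'–C7' are added last.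
- Stereochemistry: C2' and C3' come from catalyst control over which vinyl group and which face are epoxidised, C2' being inverted once, stereospecifically, in the Payne shift; C5' comes from the chiral chromium catalyst of the last coupling.

Key step: step 1

Assumption: the sense of induction of the two chiral catalysts cannot be read from a model for these substrates, so the ligand enantiomer in steps 1 and 6 is fixed by a first trial (the (4S)-ligand is written for step 6); the dienol and hydrangetin are taken as purchasable.

**Route**

Step 1
Reactants: 1 3-methylpenta-1,4-dien-3-ol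
Product: 2 (2R)-2-[(2S)-oxiran-2-yl]but-3-en-2-ol
Conditions: Hf(OtBu)4 (10 mol %), trans-N,N'-dihydroxy-N,N'-bis(diphenylacetyl)cyclohexane-1,2-diamine (12 mol %, whichever enantiomer gives 2), DMPU, cumene hydroperoxide (1.1 equiv), 4 Å MS, toluene, 0 °C to rt
Reagents that add atoms: cumene hydroperoxide, CC(C)(OO)c1ccccc1
Why: Proposed new method: the dienol should bind as its alkoxide to the tetravalent hafnium–bishydroxamate complex beside an η2-cumyl peroxide, and the peroxide oxygen is then passed in one concerted step to the vinyl group that the C2-symmetric ligand holds under it, so that C1'–O and C2'–O form together; the closest known reactions are the hafnium- and zirconium–bishydroxamic acid epoxidation and kinetic resolution of tertiary allylic alcohols and the Sharpless desymmetrisation of secondary divinyl carbinols. The oxirane closes by this single [2+1] oxygen-atom transfer to C1'=C2', not by a stepwise exo or endo closure. C2' is set by the alkene face that the ligand turns toward the peroxide, and C3' by which of the two enantiotopic vinyl groups reacts, the two choices being coupled because methyl and the unreacted vinyl group must share the remaining sites around the bound alkoxide. The step needs group and face selectivity for the (2'S,3'R) isomer (the two C–O bonds anti in the zigzag drawing) and mono-epoxidation; the tertiary alkoxide anchors both alkenes to the metal, methyl is expected to take the crowded site that hydrogen occupies in secondary carbinols, and only 1.1 equiv of peroxide is offered. Any minor enantiomer still carries the vinyl group and face that the catalyst prefers and should be consumed as the bis-epoxide, which raises the enantiomeric purity of 2.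

Step 2
Reactants: 2 (2R)-2-[(2S)-oxiran-2-yl]but-3-en-2-ol
Product: 3 [(2R,3R)-3-ethenyl-3-methyloxiran-2-yl]methanol
Conditions: 0.5 M aq NaOH, tBuOH, 0 °C to rt; NH4Cl, NaCl, extraction with EtOAc; solution used without concentration to dryness
Reagents that add atoms: none
Why: Payne rearrangement: the C3' alkoxide opens the terminal oxirane at C2' by 3-exo-tet backside attack, which inverts C2' (S in 2, R in 3) and leaves C3' untouched, and the equilibrium should favour the trisubstituted oxirane with the primary alkoxide.

Step 3
Reactants: 3 [(2R,3R)-3-ethenyl-3-methyloxiran-2-yl]methanol; 4 7-hydroxy-8-methoxy-2H-chromen-2-one (hydrangetin)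
Product: 5 7-{[(2R,3R)-3-ethenyl-3-methyloxiran-2-yl]methoxy}-8-methoxy-2H-chromen-2-one
Conditions: PPh3, DIAD, THF, 0 °C to rt
Reagents that add atoms: none
Why: Mitsunobu reaction: the acidic coumarin phenol displaces the activated primary C1' oxygen by SN2 at a carbon that is no stereocentre, so the oxirane and both stereocentres pass through unchanged.

Step 4
Reactants: 5 7-{[(2R,3R)-3-ethenyl-3-methyloxiran-2-yl]methoxy}-8-methoxy-2H-chromen-2-one
Product: 7 7-{[(2R,3R)-3-(2-hydroxyethyl)-3-methyloxiran-2-yl]methoxy}-8-methoxy-2H-chromen-2-one, via alkylborane 6 (not isolated)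
Conditions: 9-BBN (1.5 equiv), THF, 0 °C to rt; then 3 M aq NaOAc, 30% H2O2, 0 °C to rt
Reagents that add atoms: hydrogen peroxide, OO
Why: Hydroboration–oxidation: the bulky dialkylborane should place boron on the terminal C5' of the monosubstituted alkene much faster than it touches the electron-poor coumarin C3=C4 bond or the lactone, and acetate-buffered peroxide oxidises the C–B bond without opening the lactone; no stereocentre is formed.

Step 5
Reactants: 7 7-{[(2R,3R)-3-(2-hydroxyethyl)-3-methyloxiran-2-yl]methoxy}-8-methoxy-2H-chromen-2-one
Product: 8 2-[(2R,3R)-3-{[(8-methoxy-2-oxo-2H-chromen-7-yl)oxy]methyl}-2-methyloxiran-2-yl]acetaldehyde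
Conditions: Dess–Martin periodinane, NaHCO3, CH2Cl2, 0 °C to rt; crude aldehyde used at once
Reagents that add atoms: none
Why: Dess–Martin oxidation under bicarbonate buffer stops at the aldehyde under neutral, non-enolising conditions, which should spare the β,γ-epoxy aldehyde from β-elimination.

Step 6
Reactants: 8 2-[(2R,3R)-3-{[(8-methoxy-2-oxo-2H-chromen-7-yl)oxy]methyl}-2-methyloxiran-2-yl]acetaldehyde; 9 1-bromo-2-methylprop-1-ene
Product: 12 7-{[(2R,3R)-3-[(2R)-2-hydroxy-4-methylpent-3-en-1-yl]-3-methyloxiran-2-yl]methoxy}-8-methoxy-2H-chromen-2-one (the target), via alkenylchromium chloride 10 (not isolated), via zirconium alkoxide 11 (not isolated)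
Conditions: CrCl2 (10 mol %), N-{2-[(4S)-4-isopropyl-4,5-dihydro-1,3-oxazol-2-yl]-6-methylphenyl}methanesulfonamide (12 mol %), 1,8-bis(dimethylamino)naphthalene (12 mol %), NiCl2(2,9-dimethyl-1,10-phenanthroline) (2 mol %), Mn (2 equiv), Cp2ZrCl2 (1.2 equiv), LiCl (2 equiv), MeCN, rt; then aq NaHCO3
Reagents that add atoms: none
Why: Catalytic asymmetric Nozaki–Hiyama–Kishi coupling: zerovalent nickel inserts into the C–Br bond, the alkenyl group passes to ligand-bound trivalent chromium and adds only to the aldehyde (lactone, oxirane and aryl ethers are inert to this weakly basic nucleophile), Cp2ZrCl2 takes over the alkoxide and Mn returns chromium to the divalent state, while the sulfonamide–oxazoline ligand directs the alkenyl group to the Si face of the aldehyde and so sets C5' as R.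

**Compound list**

1 | 3-methylpenta-1,4-dien-3-ol | C=CC(C)(O)C=C | starting material
2 | (2R)-2-[(2S)-oxiran-2-yl]but-3-en-2-ol | C1O[C@@H]1[C@](C)(O)C=C | intermediate
3 | [(2R,3R)-3-ethenyl-3-methyloxiran-2-yl]methanol | OC[C@H]1O[C@]1(C)C=C | intermediate
4 | 7-hydroxy-8-methoxy-2H-chromen-2-one (hydrangetin) | COc1c(O)ccc2ccc(=O)oc12 | starting material
5 | 7-{[(2R,3R)-3-ethenyl-3-methyloxiran-2-yl]methoxy}-8-methoxy-2H-chromen-2-one | COc1c(OC[C@H]2O[C@]2(C)C=C)ccc2ccc(=O)oc12 | intermediate
6 | 7-({(2R,3R)-3-[2-(9-borabicyclo[3.3.1]nonan-9-yl)ethyl]-3-methyloxiran-2-yl}methoxy)-8-methoxy-2H-chromen-2-one (formed in the flask) | COc1c(OC[C@H]2O[C@]2(C)CCB3C4CCCC3CCC4)ccc2ccc(=O)oc12 | intermediate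
7 | 7-{[(2R,3R)-3-(2-hydroxyethyl)-3-methyloxiran-2-yl]methoxy}-8-methoxy-2H-chromen-2-one | COc1c(OC[C@H]2O[C@]2(C)CCO)ccc2ccc(=O)oc12 | intermediate
8 | 2-[(2R,3R)-3-{[(8-methoxy-2-oxo-2H-chromen-7-yl)oxy]methyl}-2-methyloxiran-2-yl]acetaldehyde | COc1c(OC[C@H]2O[C@]2(C)CC=O)ccc2ccc(=O)oc12 | intermediate
9 | 1-bromo-2-methylprop-1-ene | CC(C)=CBr | starting material
10 | dichloro(2-methylprop-1-en-1-yl)chromium, trivalent chromium, bound to the sulfonamide ligand (ligand not drawn; formed in the flask) | CC(C)=C[Cr](Cl)Cl | intermediate
11 | chlorobis(cyclopentadienyl)zirconium O5'-alkoxide of 12 (formed in the flask) | COc1c(OC[C@H]2O[C@]2(C)C[C@@H](O[Zr](Cl)(C3C=CC=C3)C3C=CC=C3)C=C(C)C)ccc2ccc(=O)oc12 | intermediate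
12 | 7-{[(2R,3R)-3-[(2R)-2-hydroxy-4-methylpent-3-en-1-yl]-3-methyloxiran-2-yl]methoxy}-8-methoxy-2H-chromen-2-one | COc1c(OC[C@H]2O[C@]2(C)C[C@@H](O)C=C(C)C)ccc2ccc(=O)oc12 | target

**Step count and risks**

Total steps: 6. Longest linear sequence: 6 steps (1 to 12).

The three steps most likely to fail:

First, step 1. The catalyst may not tell methyl from the spectator vinyl group at the bound tertiary alkoxide, so that the wrong vinyl group or face is epoxidised. Turnover may also be slow, or the second alkene may be epoxidised too early. The fallback uses known chemistry and sets out from 1. A rhenium-oxo-catalysed 1,3-transposition of the tertiary allylic alcohol (Ph3SiOReO3, Et2O, −50 to 0 °C) should give the conjugated (2E)-3-methylpenta-2,4-dien-1-ol F1. The E isomer has to be separated from any Z isomer, which would give the wrong oxirane diastereomer. Sharpless asymmetric epoxidation of the allylic C2=C3 bond of F1 (Ti(OiPr)4, D-(−)-diethyl tartrate, tBuOOH, 4 Å MS, CH2Cl2, −20 °C) should then give the (2R,3R)-epoxy alcohol directly. D-(−)-tartrate is chosen as the antipode of the tartrate that gives (2S,3S)-epoxygeraniol. The fallback comes back to the route at 3, and neither 2 nor the Payne shift is then needed.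

Second, step 6. Facial control by the ligand may be weak for this β-branched aliphatic aldehyde with a sluggish alkenyl bromide. The oxirane may also be opened, by β-elimination from the aldehyde or by the metal alkoxide, in the Lewis-acidic medium. The fallback sets out from 8 and moves the stereocontrol from C–C bond formation to a ketone reduction. Coupling of 8 with 9 without chiral ligand (CrCl2, NiCl2 cat., DMF, rt) should give the C5'-epimeric allylic alcohols F2. Oxidation with MnO2 (CH2Cl2, rt) should give the β,γ-epoxy enone F3. Corey–Bakshi–Shibata reduction should then deliver the (5'R)-alcohol, with the alkenyl group acting as the large substituent. It uses (S)-1-methyl-3,3-diphenyltetrahydro-1H,3H-pyrrolo[1,2-c][1,3,2]oxazaborole and catecholborane in toluene at −78 °C. The fallback comes back to the route at 12.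

Third, step 4. Boron hydride may be delivered to the allylic oxirane (reductive SN2'-type opening) or to the coumarin, and the lactone or oxirane may be damaged in the oxidative work-up. The fallback sets out from 5 and uses no hydride reagent. An aldehyde-selective Wacker oxidation (PdCl2(PhCN)2, CuCl2, AgNO2, O2, tBuOH/MeNO2, rt) should oxidise the terminal carbon of the vinyl group, steered by the allylic oxygen and the fully substituted C3'. This gives the aldehyde in one operation and bypasses 7 and step 5; it makes no new compound, F0. The fallback comes back to the route at 8.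

**Further compounds**

F1 | step 1 | (2E)-3-methylpenta-2,4-dien-1-ol | OC/C=C(C)/C=C
F2 | step 6 | 7-{[(2R,3R)-3-(2-hydroxy-4-methylpent-3-en-1-yl)-3-methyloxiran-2-yl]methoxy}-8-methoxy-2H-chromen-2-one, both C5' epimers | COc1c(OC[C@H]2O[C@]2(C)CC(O)C=C(C)C)ccc2ccc(=O)oc12
F3 | step 6 | 8-methoxy-7-{[(2R,3R)-3-methyl-3-(4-methyl-2-oxopent-3-en-1-yl)oxiran-2-yl]methoxy}-2H-chromen-2-one | COc1c(OC[C@H]2O[C@]2(C)CC(=O)C=C(C)C)ccc2ccc(=O)oc12
F0 | step 4 | none | none
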